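**Retrosynthetic overview**

1. The target is released last from its tri-Boc derivative by acidolysis of three carbamates.
2. Feature: in the 2-amino-4,5-dihydroimidazole ring, N3, C4 (the indolyl-bearing stereocentre) and C5 are the three atoms of an aziridine, and C2 with N1 and the exocyclic nitrogen is a guanidine carbon attached to that aziridine nitrogen. Cutting N1–C5 therefore leads to an (R)-2-(indol-3-yl)-1-amidinoaziridine, which iodide should expand to the five-membered cyclic guanidine.
3. The amidinoaziridine comes from the NH-aziridine and di-Boc-triflylguanidine; the NH-aziridine from an (S)-azido alcohol (phosphine-mediated closure with inversion); the azido alcohol from an (S)-chlorohydrin made by asymmetric transfer hydrogenation of an α-chloroketone, which sets the only stereocentre.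
4. The α-chloroketone comes from 2,5-dibromoindole and chloroacetyl chloride; 2,5-dibromoindole from 5-bromooxindole and POBr3.
5. Ring order: the indole bicycle is bought in as the oxindole, the aziridine is closed in step 6, the imidazoline in step 8.

Key step: step 8

Remark: the target is taken as the neutral free base drawn, and the tri-Boc compound 14 is written as its endocyclic C2=N3 tautomer (the exocyclic C=N–Boc tautomer is the same compound for this route).

**Route**

Step 1
Reactants: 1 5-bromooxindole
Product: 2 2,5-dibromo-1H-indole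
Conditions: POBr3, imidazole, ClCH2CH2Cl, 80 °C
Reagents that add atoms: phosphorus oxybromide, O=P(Br)(Br)Br
Why: Dehydroxy-bromination of a lactam (Vilsmeier-type activation): the oxindole reacts through its 2-hydroxyindole tautomer, O-phosphorylation makes C2 electrophilic, bromide adds, and loss of the phosphorus leaving group aromatises the ring to the 2-bromoindole.

Step 2
Reactants: 2 2,5-dibromo-1H-indole; 3 chloroacetyl chloride
Product: 4 2-chloro-1-(2,5-dibromo-1H-indol-3-yl)ethan-1-one
Conditions: Et2AlCl, CH2Cl2, 0 °C
Reagents that add atoms: none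
Why: Friedel–Crafts acylation at C3, the only free nucleophilic position of the pyrrole ring, with Et2AlCl activating the acid chloride and consuming the hydrogen chloride so that the acid-labile 2-bromoindole is not exposed to protic acid.

Step 3
Reactants: 4 2-chloro-1-(2,5-dibromo-1H-indol-3-yl)ethan-1-one
Product: 5 tert-butyl 2,5-dibromo-3-(2-chloroacetyl)indole-1-carboxylate
Conditions: Boc2O, DMAP (5 mol %), MeCN, 0 °C → rt
Reagents that add atoms: di-tert-butyl dicarbonate, CC(C)(C)OC(=O)OC(=O)OC(C)(C)C
Why: DMAP-catalysed N-acylation of the acidic 3-acylindole N–H, which also removes the vinylogous-amide deactivation of the ketone and lowers the donor strength of the indole for the later steps.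

Step 4
Reactants: 5 tert-butyl 2,5-dibromo-3-(2-chloroacetyl)indole-1-carboxylate
Product: 6 tert-butyl 2,5-dibromo-3-[(1S)-2-chloro-1-hydroxyethyl]indole-1-carboxylate
Conditions: RuCl[(R,R)-TsDPEN](p-cymene) (2 mol %), HCO2H/Et3N (5:2), EtOAc, 25–30 °C
Reagents that add atoms: none
Why: Noyori–Ikariya asymmetric transfer hydrogenation of an α-chloro aryl ketone, in which the six-membered Ru–H/N–H transition state places the heteroaryl group against the η6-arene, so that the (R,R) catalyst should give the (S)-chlorohydrin in the same sense as (S)-2-chloro-1-phenylethanol from phenacyl chloride.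

Step 5
Reactants: 6 tert-butyl 2,5-dibromo-3-[(1S)-2-chloro-1-hydroxyethyl]indole-1-carboxylate
Product: 7 tert-butyl 3-[(1S)-2-azido-1-hydroxyethyl]-2,5-dibromoindole-1-carboxylate
Conditions: NaN3, NaI (cat.), DMF, 50 °C
Reagents that add atoms: sodium azide, [N-]=[N+]=[N-].[Na+]
Why: SN2 displacement of the primary chloride by azide, which leaves the carbinol stereocentre untouched, and the C2 bromide is not activated towards substitution once the ketone is reduced.

Step 6
Reactants: 7 tert-butyl 3-[(1S)-2-azido-1-hydroxyethyl]-2,5-dibromoindole-1-carboxylate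
Product: 10 tert-butyl 3-[(2R)-aziridin-2-yl]-2,5-dibromoindole-1-carboxylate, via iminophosphorane 8 (not isolated), via oxazaphospholidine 9 (not isolated)
Conditions: PPh3, MeCN, rt → 80 °C
Reagents that add atoms: none
Why: Staudinger reaction followed by aziridine closure: the iminophosphorane binds the hydroxyl oxygen to phosphorus, and nitrogen then displaces triphenylphosphine oxide from the carbinol carbon from the rear, so the (S)-alcohol is inverted to the (R)-aziridine.

Step 7
Reactants: 10 tert-butyl 3-[(2R)-aziridin-2-yl]-2,5-dibromoindole-1-carboxylate; 11 N,N'-di-Boc-N''-triflylguanidine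
Product: 12 tert-butyl 3-[(2R)-1-[N,N'-bis(tert-butoxycarbonyl)carbamimidoyl]aziridin-2-yl]-2,5-dibromoindole-1-carboxylate
Conditions: Et3N, CH2Cl2, 0 °C → rt
Reagents that add atoms: none
Why: Guanylation by addition–elimination: the unhindered aziridine N–H adds to the triflyl-activated guanidine carbon and triflamide is expelled, with no bond to the stereocentre made or broken.

Step 8
Reactants: 12 tert-butyl 3-[(2R)-1-[N,N'-bis(tert-butoxycarbonyl)carbamimidoyl]aziridin-2-yl]-2,5-dibromoindole-1-carboxylate
Product: 14 tert-butyl (4R)-2-[(tert-butoxycarbonyl)amino]-4-[2,5-dibromo-1-(tert-butoxycarbonyl)indol-3-yl]-4,5-dihydroimidazole-1-carboxylate, via sodium iodoethylguanidinate 13 (not isolated)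
Conditions: NaI (20 mol %), dry acetone, 25 → 45 °C
Reagents that add atoms: none
Why: Heine-type isomerisation: the di-Boc-amidino group turns the aziridine nitrogen into a stabilised leaving group, so iodide should open the ring by SN2 at the unhindered CH2 to give the guanidinate 13, whose Boc-bearing nitrogen then displaces iodide and forms the N1–C5 bond. The closest known reaction is the NaI-catalysed isomerisation of N-acyl and N-imidoyl aziridines to oxazolines and imidazolines. The imidazoline closes in the 5-exo-tet mode; attack by the nitrogen that came from the aziridine only regenerates 12, and attack by a Boc carbonyl oxygen would need a seven-membered ring. No stereocentre is created, and C4 keeps the (R) configuration of the aziridine because neither displacement takes place at it. The step needs SN2 rather than SN1 opening and attack at CH2 rather than at the benzylic carbon, which are favoured by the N-Boc and C2–Br groups (weaker electron release from the indole), by the crowding of the benzylic carbon between C2–Br and the peri C4–H, and by neutral conditions with substoichiometric iodide. If some opening does occur at the benzylic carbon, iodide entry and nitrogen re-closure are two inversions and the two ring nitrogens become tautomerically equivalent after Boc removal, so this leak still leads to the same target with the same configuration provided the benzylic iodide closes faster than it exchanges with iodide.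

Step 9
Reactants: 14 tert-butyl (4R)-2-[(tert-butoxycarbonyl)amino]-4-[2,5-dibromo-1-(tert-butoxycarbonyl)indol-3-yl]-4,5-dihydroimidazole-1-carboxylate
Product: 16 (4R)-4-(2,5-dibromo-1H-indol-3-yl)-4,5-dihydro-1H-imidazol-2-amine, via trifluoroacetate salt 15 (not isolated)
Conditions: CF3CO2H/CH2Cl2 (1:2), 0 °C → rt; then cold 1 M NaOH (aq), extraction
Reagents that add atoms: none
Why: Acidolysis of the three tert-butyl carbamates (loss of tert-butyl cation, then decarboxylation) under anhydrous conditions that spare the 2-bromoindole, followed by liberation of the free cyclic guanidine from its salt, with the C4 stereocentre not involved.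

**Compound list**

1 | 5-bromooxindole (5-bromo-1,3-dihydro-2H-indol-2-one) | O=C1Cc2cc(Br)ccc2N1 | starting material
2 | 2,5-dibromo-1H-indole | Brc1cc2cc(Br)ccc2[nH]1 | intermediate
3 | chloroacetyl chloride | ClCC(Cl)=O | starting material
4 | 2-chloro-1-(2,5-dibromo-1H-indol-3-yl)ethan-1-one | O=C(CCl)c1c(Br)[nH]c2ccc(Br)cc12 | intermediate
5 | tert-butyl 2,5-dibromo-3-(2-chloroacetyl)indole-1-carboxylate | O=C(CCl)c1c(Br)n(C(=O)OC(C)(C)C)c2ccc(Br)cc12 | intermediate
6 | tert-butyl 2,5-dibromo-3-[(1S)-2-chloro-1-hydroxyethyl]indole-1-carboxylate | O[C@H](CCl)c1c(Br)n(C(=O)OC(C)(C)C)c2ccc(Br)cc12 | intermediate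
7 | tert-butyl 3-[(1S)-2-azido-1-hydroxyethyl]-2,5-dibromoindole-1-carboxylate | O[C@H](CN=[N+]=[N-])c1c(Br)n(C(=O)OC(C)(C)C)c2ccc(Br)cc12 | intermediate
8 | iminophosphorane, tert-butyl 2,5-dibromo-3-[(1S)-1-hydroxy-2-[(triphenyl-λ5-phosphanylidene)amino]ethyl]indole-1-carboxylate (not isolated) | O[C@H](CN=P(c1ccccc1)(c1ccccc1)c1ccccc1)c1c(Br)n(C(=O)OC(C)(C)C)c2ccc(Br)cc12 | intermediate
9 | oxazaphospholidine, tert-butyl 2,5-dibromo-3-[(5S)-2,2,2-triphenyl-1,3,2λ5-oxazaphospholidin-5-yl]indole-1-carboxylate (not isolated) | O1[C@H](CNP1(c2ccccc2)(c3ccccc3)c4ccccc4)c5c(Br)n(C(=O)OC(C)(C)C)c6ccc(Br)cc56 | intermediate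
10 | tert-butyl 3-[(2R)-aziridin-2-yl]-2,5-dibromoindole-1-carboxylate | N1[C@H](c2c(Br)n(C(=O)OC(C)(C)C)c3ccc(Br)cc23)C1 | intermediate
11 | N,N'-di-Boc-N''-triflylguanidine | CC(C)(C)OC(=O)NC(=NS(=O)(=O)C(F)(F)F)NC(=O)OC(C)(C)C | starting material
12 | tert-butyl 3-[(2R)-1-[N,N'-bis(tert-butoxycarbonyl)carbamimidoyl]aziridin-2-yl]-2,5-dibromoindole-1-carboxylate | CC(C)(C)OC(=O)NC(=NC(=O)OC(C)(C)C)N1[C@H](c2c(Br)n(C(=O)OC(C)(C)C)c3ccc(Br)cc23)C1 | intermediate
13 | sodium salt of the ring-opened N-[(1R)-1-(1-Boc-2,5-dibromoindol-3-yl)-2-iodoethyl]-N',N''-di-Boc-guanidine (not isolated) | [Na+].CC(C)(C)OC(=O)NC(=NC(=O)OC(C)(C)C)[N-][C@@H](CI)c1c(Br)n(C(=O)OC(C)(C)C)c2ccc(Br)cc12 | intermediate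
14 | tert-butyl (4R)-2-[(tert-butoxycarbonyl)amino]-4-[2,5-dibromo-1-(tert-butoxycarbonyl)indol-3-yl]-4,5-dihydroimidazole-1-carboxylate | CC(C)(C)OC(=O)NC1=N[C@H](c2c(Br)n(C(=O)OC(C)(C)C)c3ccc(Br)cc23)CN1C(=O)OC(C)(C)C | intermediate
15 | trifluoroacetate salt of the target (not isolated) | NC1=[NH+][C@H](c2c(Br)[nH]c3ccc(Br)cc23)CN1.[O-]C(=O)C(F)(F)F | intermediate
16 | (4R)-4-(2,5-dibromo-1H-indol-3-yl)-4,5-dihydro-1H-imidazol-2-amine (CNP0165428.1) | NC1=N[C@H](c2c(Br)[nH]c3ccc(Br)cc23)CN1 | target

**Step count and risks**

Total steps: 9. Longest linear sequence: 9 steps, from 5-bromooxindole 1.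

Steps most likely to fail:

1. Step 8 (ring expansion). The ring opening may drift to the benzylic carbon, where ionisation or iodide-for-iodide exchange before re-closure would erode the configuration, or the N-alkylation may be slow enough for the activated aziridine to decompose. The fallback sets out from 7 and returns at 16; it builds the imidazoline by dehydrative cyclisation of an open-chain guanidine instead of by aziridine expansion.
   - The azide of 7 would be reduced with PMe3 in wet THF at room temperature, where hydrolysis of the iminophosphorane should outrun aziridine closure, to the amino alcohol tert-butyl 3-[(1S)-2-amino-1-hydroxyethyl]-2,5-dibromoindole-1-carboxylate F1.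
   - Guanylation of the primary amine with 11 (Et3N, CH2Cl2) should give the hydroxy guanidine tert-butyl 3-[(1S)-2-[N',N''-bis(tert-butoxycarbonyl)guanidino]-1-hydroxyethyl]-2,5-dibromoindole-1-carboxylate F2.
   - Intramolecular Mitsunobu N-alkylation (PPh3, diisopropyl azodicarboxylate, THF, 0 °C → rt) would close the ring at the benzylic carbon with inversion to tert-butyl (5R)-2-[(tert-butoxycarbonyl)imino]-5-[2,5-dibromo-1-(tert-butoxycarbonyl)indol-3-yl]imidazolidine-1-carboxylate F3.
   - CF3CO2H and then NaOH, as in step 9, would give 16. Nitrogen enters the benzylic carbon from the face opposite the hydroxyl, as in the aziridine route, so the (S)-alcohol again leads to the (R)-target.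

2. Step 4 (asymmetric transfer hydrogenation). The ketone sits between C2–Br and the peri C4–H, so the heteroaryl group may twist out of the plane needed for the arene contact, giving poor facial discrimination or slow turnover. The fallback sets out from 5 and returns at 6: Corey–Bakshi–Shibata reduction with (S)-2-methyl-CBS-oxazaborolidine (0.2 equiv) and BH3·SMe2 in THF at −20 °C. Its selectivity rests on the size difference between the bulky heteroaryl group and CH2Cl rather than on an arene contact, so the crowding helps, and it should give the same (S)-chlorohydrin; no new compound is involved.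

3. Step 6 (aziridine closure). The displacement takes place at a congested benzylic carbon, so the phosphorus-bound intermediate may stall and be hydrolysed to the amino alcohol instead of closing. The fallback sets out from 7 and returns at 10; it separates activation from closure.
   - Mesylation (MsCl, Et3N, CH2Cl2, −20 °C) would give tert-butyl 3-[(1S)-2-azido-1-(methanesulfonyloxy)ethyl]-2,5-dibromoindole-1-carboxylate F4.
   - Reduction of the azide with PMe3 in wet THF would give the amino mesylate tert-butyl 3-[(1S)-2-amino-1-(methanesulfonyloxy)ethyl]-2,5-dibromoindole-1-carboxylate F5.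
   - On warming with Et3N, F5 should close by intramolecular SN2 displacement of the sulfonate with inversion to the (R)-aziridine 10.

**Further compounds**

F1 | step 8 | tert-butyl 3-[(1S)-2-amino-1-hydroxyethyl]-2,5-dibromoindole-1-carboxylate | O[C@H](CN)c1c(Br)n(C(=O)OC(C)(C)C)c2ccc(Br)cc12
F2 | step 8 | tert-butyl 3-[(1S)-2-[N',N''-bis(tert-butoxycarbonyl)guanidino]-1-hydroxyethyl]-2,5-dibromoindole-1-carboxylate | O[C@H](CNC(=NC(=O)OC(C)(C)C)NC(=O)OC(C)(C)C)c1c(Br)n(C(=O)OC(C)(C)C)c2ccc(Br)cc12
F3 | step 8 | tert-butyl (5R)-2-[(tert-butoxycarbonyl)imino]-5-[2,5-dibromo-1-(tert-butoxycarbonyl)indol-3-yl]imidazolidine-1-carboxylate | CC(C)(C)OC(=O)N=C1NC[C@@H](c2c(Br)n(C(=O)OC(C)(C)C)c3ccc(Br)cc23)N1C(=O)OC(C)(C)C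
F0 | step 4 | none | none
F4 | step 6 | tert-butyl 3-[(1S)-2-azido-1-(methanesulfonyloxy)ethyl]-2,5-dibromoindole-1-carboxylate | CS(=O)(=O)O[C@H](CN=[N+]=[N-])c1c(Br)n(C(=O)OC(C)(C)C)c2ccc(Br)cc12
F5 | step 6 | tert-butyl 3-[(1S)-2-amino-1-(methanesulfonyloxy)ethyl]-2,5-dibromoindole-1-carboxylate | CS(=O)(=O)O[C@H](CN)c1c(Br)n(C(=O)OC(C)(C)C)c2ccc(Br)cc12
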